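The route cuts ring B across C1'–C2' and C5'–C6', so the depside ester is in place before the ring exists. Ring B carries two unlike meta oxygens (OMe at C2', aroyloxy at C4') around the C3' methyl, and its C1' ester and C6' methyl form a but-2-ynoate unit. One Diels–Alder reaction with methyl but-2-ynoate, followed by loss of methanol, therefore closes and aromatises ring B with both oxygens already differentiated. The precursor is the dienol ester of masked haematommic acid (two PMB ethers, C3 dioxolane) whose diene ends in a dimethyl ketene acetal. All three masks later fall in one acidic step.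

Key step: step 8

Remark on stereochemistry: the target has no stereocentre, stereogenic axis or configurable double bond. It is achiral, so no enantiomer has to be selected and no step sets configuration.

Remark on locants: unprimed numbers refer to ring A (the acid part) and primed numbers to ring B.

Remark on protecting groups: O2 and O4 of ring A carry 4-methoxybenzyl (PMB) ethers rather than plain benzyl ethers. A 2-aryl-1,3-dioxolane is a benzylidene-type acetal that hydrogenolysis can reduce. PMB ethers and the dioxolane leave together under TFA, so no reductive step is needed.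

Step 1
Reactants: 1 methyl orsellinate (methyl 2,4-dihydroxy-6-methylbenzoate)
Product: 2 methyl haematommate (methyl 3-formyl-2,4-dihydroxy-6-methylbenzoate)
Conditions: Cl2CHOMe (1.1 equiv), TiCl4 (2.2 equiv), CH2Cl2, −10 to 0 °C; 1 M aq HCl; chromatography
Reagents that add atoms: dichloromethyl methyl ether, COC(Cl)Cl; water, O
Why: Rieche formylation, in which titanium bound to the phenol oxygens should steer the chloro(methoxy)methyl cation to C3 between them, any more polar 5-formyl isomer being removed by chromatography.

Step 2
Reactants: 2 methyl haematommate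
Product: 3 methyl 3-formyl-2,4-bis[(4-methoxybenzyl)oxy]-6-methylbenzoate
Conditions: PMBCl (2.5 equiv), K2CO3 (3 equiv), DMF, 65 °C
Reagents that add atoms: 4-methoxybenzyl chloride, COc1ccc(CCl)cc1
Why: Williamson ether synthesis, in which warm carbonate in DMF breaks the hydrogen bonds of both phenols and the non-enolisable aldehyde and the hindered ester are untouched.

Step 3
Reactants: 3 methyl 3-formyl-2,4-bis[(4-methoxybenzyl)oxy]-6-methylbenzoate
Product: 4 methyl 3-(1,3-dioxolan-2-yl)-2,4-bis[(4-methoxybenzyl)oxy]-6-methylbenzoate
Conditions: TMSOCH2CH2OTMS (1.5 equiv), TMSOTf (5 mol %), CH2Cl2, −78 to −20 °C; pyridine quench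
Reagents that add atoms: 1,2-bis(trimethylsilyloxy)ethane, C[Si](C)(C)OCCO[Si](C)(C)C
Why: Noyori acetalisation, in which irreversible formation of the disiloxane drives the flanked aldehyde to the dioxolane at a temperature low enough for the PMB ethers to survive.

Step 4
Reactants: 4 methyl 3-(1,3-dioxolan-2-yl)-2,4-bis[(4-methoxybenzyl)oxy]-6-methylbenzoate
Product: 5 3-(1,3-dioxolan-2-yl)-2,4-bis[(4-methoxybenzyl)oxy]-6-methylbenzoic acid
Conditions: KOH (10 equiv), DMSO/H2O (4:1), 100 °C; cold 10% aq citric acid to pH 5, EtOAc
Reagents that add atoms: potassium hydroxide, [K+].[OH-]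
Why: Saponification of a di-ortho-substituted benzoate needs poorly solvated hydroxide in hot aqueous DMSO, to which acetal and ethers are inert, and the cold weak-acid work-up spares the dioxolane.

Step 5
Reactants: 6 trimethyl orthopropionate
Product: 7 1,1-dimethoxyprop-1-ene
Conditions: Al(OtBu)3 (10 mol %), neat, reflux under N2, slow fractional distillation into a receiver over K2CO3; redistil
Reagents that add atoms: none
Why: Aluminium-alkoxide-promoted dealcoholation of an orthoester to a ketene acetal, pulled forward by continuous removal of methanol and of the product, both of which boil below the orthoester.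

Step 6
Reactants: 7 1,1-dimethoxyprop-1-ene; 8 acetyl chloride
Product: 9 4,4-dimethoxy-3-methylbut-3-en-2-one
Conditions: Et3N (1.3 equiv), Et2O, 0 °C to rt; filter; distil under reduced pressure
Reagents that add atoms: none
Why: C-acylation of a ketene acetal at its nucleophilic β-carbon gives an acyl dimethoxycarbenium ion, whose very acidic α-proton should be taken by the amine faster than chloride can attack a methyl group.

Step 7
Reactants: 5 3-(1,3-dioxolan-2-yl)-2,4-bis[(4-methoxybenzyl)oxy]-6-methylbenzoic acid; 9 4,4-dimethoxy-3-methylbut-3-en-2-one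
Product: 12 4,4-dimethoxy-3-methylbuta-1,3-dien-2-yl 3-(1,3-dioxolan-2-yl)-2,4-bis[(4-methoxybenzyl)oxy]-6-methylbenzoate, via ring A acid chloride 10 (not isolated), via potassium dienolate 11 (not isolated)
Conditions: (a) 5, Ghosez reagent (1.05 equiv), CH2Cl2, 0 °C to rt, evaporate; (b) 9 (1.2 equiv), KHMDS (1.15 equiv), THF/DMPU (5:1), −78 °C; (c) 10 in THF added to 11, −78 to −20 °C; cold aq NaHCO3, Et2O with 1% Et3N; filtration through Et3N-deactivated alumina
Reagents that add atoms: 1-chloro-N,N,2-trimethylprop-1-en-1-amine, CC(C)=C(Cl)N(C)C (chlorine of 10 only); potassium bis(trimethylsilyl)amide, C[Si](C)(C)[N-][Si](C)(C)C.[K+] (potassium of 11 only)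
Why: The α-chloroenamine makes the acid chloride without releasing HCl, only the acetyl CH3 of 9 can be deprotonated, and O-acylation of a dissociated potassium enolate by a hard, di-ortho-substituted aroyl chloride is the established enol ester synthesis.

Step 8
Reactants: 12 4,4-dimethoxy-3-methylbuta-1,3-dien-2-yl 3-(1,3-dioxolan-2-yl)-2,4-bis[(4-methoxybenzyl)oxy]-6-methylbenzoate; 13 methyl but-2-ynoate
Product: 15 methyl 4-({3-(1,3-dioxolan-2-yl)-2,4-bis[(4-methoxybenzyl)oxy]-6-methylbenzoyl}oxy)-2-methoxy-3,6-dimethylbenzoate, via cyclohexadiene ketal adduct 14 (not isolated)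
Conditions: 13 (10 equiv, neat), powdered activated 4 Å MS, base-washed sealed tube, Ar, 135 °C; excess 13 recovered by distillation
Reagents that add atoms: none
Why: Proposed new method: the two methoxy groups on the acetal terminus and the aroyloxy oxygen on the inner carbon next to the CH2 group all polarise diene 12 towards that unsubstituted CH2, so a normal-electron-demand, concerted but strongly asynchronous [4+2] cycloaddition is expected in which the CH2 bonds first to the β-carbon of 13 (C5'–C6') and the acetal carbon then closes onto the α-carbon (C1'–C2'). Six-membered ring B is thereby closed in intermolecular [4+2] mode as 1,4-cyclohexadiene 14, whose C2' dimethyl ketal and C5' methylene stand 1,4 to each other, so heat expels one methanol and leaves arene 15 with a single methyl ether at C2' and the ester oxygen untouched at C4'. The closest known reaction type is the Diels–Alder/aromatisation of 1,1-dialkoxy-3-silyloxybuta-1,3-dienes with alkynoates, which gives resorcinol monomethyl ethers of the same orientation; an acyloxy group in place of silyloxy has not been shown and is a weaker donor, which is answered by working neat in excess 13 at 135 °C. No stereocentre is formed. The regiochemistry needed (C6' methyl beside C5'–H, C1' ester beside the C2' methoxy) follows from matching the donor-polarised CH2 with the electrophilic β-carbon of the ynoate, while attack through the fully substituted inner ketene acetal carbon ([2+2] mode) is sterically disfavoured. The dienol ester should survive because its carbonyl is shielded by the two ortho substituents of ring A, the medium is neutral and aprotic, the aldehyde is masked against the ketene acetal, and the sieves bind the liberated methanol before it can add to unreacted ketene acetal.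

Step 9
Reactants: 15 methyl 4-({3-(1,3-dioxolan-2-yl)-2,4-bis[(4-methoxybenzyl)oxy]-6-methylbenzoyl}oxy)-2-methoxy-3,6-dimethylbenzoate
Product: 16 2'-O-methylatranorin (methyl 4-[(3-formyl-2,4-dihydroxy-6-methylbenzoyl)oxy]-2-methoxy-3,6-dimethylbenzoate)
Conditions: TFA/CH2Cl2 (1:4), pentamethylbenzene (6 equiv), H2O (5 equiv), 0 °C to rt; aq NaHCO3
Reagents that add atoms: water, O
Why: Acidolysis, in which both aryl PMB ethers ionise in TFA with Friedel–Crafts capture of the cation by pentamethylbenzene and the electron-rich aryl dioxolane hydrolyses in the same pot, while the aryl ester, the methyl ester and the C2' methyl ether are inert to TFA.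

Compound list
1 | methyl orsellinate (methyl 2,4-dihydroxy-6-methylbenzoate) | COC(=O)c1c(C)cc(O)cc1O | starting material
2 | methyl haematommate (methyl 3-formyl-2,4-dihydroxy-6-methylbenzoate) | COC(=O)c1c(C)cc(O)c(C=O)c1O | intermediate
3 | methyl 3-formyl-2,4-bis[(4-methoxybenzyl)oxy]-6-methylbenzoate | COC(=O)c1c(C)cc(OCc2ccc(OC)cc2)c(C=O)c1OCc1ccc(OC)cc1 | intermediate
4 | methyl 3-(1,3-dioxolan-2-yl)-2,4-bis[(4-methoxybenzyl)oxy]-6-methylbenzoate | COC(=O)c1c(C)cc(OCc2ccc(OC)cc2)c(C2OCCO2)c1OCc1ccc(OC)cc1 | intermediate
5 | 3-(1,3-dioxolan-2-yl)-2,4-bis[(4-methoxybenzyl)oxy]-6-methylbenzoic acid | OC(=O)c1c(C)cc(OCc2ccc(OC)cc2)c(C2OCCO2)c1OCc1ccc(OC)cc1 | intermediate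
6 | trimethyl orthopropionate | CCC(OC)(OC)OC | starting material
7 | 1,1-dimethoxyprop-1-ene | CC=C(OC)OC | intermediate
8 | acetyl chloride | CC(=O)Cl | starting material
9 | 4,4-dimethoxy-3-methylbut-3-en-2-one | CC(=O)C(C)=C(OC)OC | intermediate
10 | 3-(1,3-dioxolan-2-yl)-2,4-bis[(4-methoxybenzyl)oxy]-6-methylbenzoyl chloride | O=C(Cl)c1c(C)cc(OCc2ccc(OC)cc2)c(C2OCCO2)c1OCc1ccc(OC)cc1 | intermediate (not isolated)
11 | potassium 4,4-dimethoxy-3-methylbuta-1,3-dien-2-olate | C=C([O-])C(C)=C(OC)OC.[K+] | intermediate (not isolated)
12 | 4,4-dimethoxy-3-methylbuta-1,3-dien-2-yl 3-(1,3-dioxolan-2-yl)-2,4-bis[(4-methoxybenzyl)oxy]-6-methylbenzoate | C=C(OC(=O)c1c(C)cc(OCc2ccc(OC)cc2)c(C2OCCO2)c1OCc1ccc(OC)cc1)C(C)=C(OC)OC | intermediate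
13 | methyl but-2-ynoate | CC#CC(=O)OC | starting material
14 | methyl 4-({3-(1,3-dioxolan-2-yl)-2,4-bis[(4-methoxybenzyl)oxy]-6-methylbenzoyl}oxy)-6,6-dimethoxy-2,5-dimethylcyclohexa-1,4-diene-1-carboxylate | COC(=O)C1=C(C)CC(OC(=O)c2c(C)cc(OCc3ccc(OC)cc3)c(C3OCCO3)c2OCc2ccc(OC)cc2)=C(C)C1(OC)OC | intermediate (not isolated)
15 | methyl 4-({3-(1,3-dioxolan-2-yl)-2,4-bis[(4-methoxybenzyl)oxy]-6-methylbenzoyl}oxy)-2-methoxy-3,6-dimethylbenzoate | COC(=O)c1c(C)cc(OC(=O)c2c(C)cc(OCc3ccc(OC)cc3)c(C3OCCO3)c2OCc2ccc(OC)cc2)c(C)c1OC | intermediate
16 | 2'-O-methylatranorin (achiral) | COC(=O)c1c(C)cc(OC(=O)c2c(C)cc(O)c(C=O)c2O)c(C)c1OC | target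

Total step count: 9. Longest linear sequence: 7 (steps 1, 2, 3, 4, 7, 8, 9).

Steps most likely to fail

Step 8. The cycloaddition may be outrun by slow thermal erosion of the diene, because the acyloxy donor is weak and the ynoate is β-substituted. The erosion pathways are addition of liberated methanol to the ketene acetal, acyl transfer from the enol ester, and [2+2] addition through the inner ketene acetal carbon. The fallback builds the ring first and the ester second, using only known chemistry. It sets out from 9, which is deprotonated as in step 7 and silylated with TMSCl to give 1,1-dimethoxy-2-methyl-3-(trimethylsilyloxy)buta-1,3-diene F1. Heating this with 13 gives methyl 6,6-dimethoxy-2,5-dimethyl-4-(trimethylsilyloxy)cyclohexa-1,4-diene-1-carboxylate F2. That adduct loses methanol to give methyl 2-methoxy-3,6-dimethyl-4-(trimethylsilyloxy)benzoate F3. Dilute aqueous acid on work-up frees methyl 4-hydroxy-2-methoxy-3,6-dimethylbenzoate F4. Acylation of this phenol with acid chloride 10 (Et3N, DMAP, CH2Cl2) comes back to the route at 15.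

Step 7. The ambident dienolate may be acylated on carbon, it may exchange protons with the product, or the ketene acetal may hydrolyse during isolation. The fallback replaces the metal enolate by a fluoride-catalysed silyl transfer and sets out from 5 and 9. Cyanuric fluoride and pyridine convert 5 into 3-(1,3-dioxolan-2-yl)-2,4-bis[(4-methoxybenzyl)oxy]-6-methylbenzoyl fluoride F5. Compound 9 is converted into 1,1-dimethoxy-2-methyl-3-(trimethylsilyloxy)buta-1,3-diene F1 as above. The two are combined in THF with a catalytic anhydrous fluoride source (TBAT). The metal-free enolate is acylated on oxygen, the silyl group leaves as the volatile fluorosilane, and no aqueous work-up is needed. The fallback comes back to the route at 12.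

Step 6. Chloride may demethylate the acyl dimethoxycarbenium intermediate before proton loss, and the amine may divert acetyl chloride into ketene. The fallback installs the two methoxy groups last and sets out from 8. AlCl3-mediated acylation of commercial 1,1-dichloroprop-1-ene (CC=C(Cl)Cl) in CH2Cl2 gives racemic 4,4,4-trichloro-3-methylbutan-2-one F6. Et3N removes hydrogen chloride to give 4,4-dichloro-3-methylbut-3-en-2-one F7. Two addition–elimination events with NaOMe (2 equiv) in MeOH then replace both chlorines. The fallback comes back to the route at 9 and also bypasses step 5.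

Further compounds
F1 | step 8 | 1,1-dimethoxy-2-methyl-3-(trimethylsilyloxy)buta-1,3-diene | C=C(O[Si](C)(C)C)C(C)=C(OC)OC
F2 | step 8 | methyl 6,6-dimethoxy-2,5-dimethyl-4-(trimethylsilyloxy)cyclohexa-1,4-diene-1-carboxylate | COC(=O)C1=C(C)CC(O[Si](C)(C)C)=C(C)C1(OC)OC
F3 | step 8 | methyl 2-methoxy-3,6-dimethyl-4-(trimethylsilyloxy)benzoate | COC(=O)c1c(C)cc(O[Si](C)(C)C)c(C)c1OC
F4 | step 8 | methyl 4-hydroxy-2-methoxy-3,6-dimethylbenzoate | COC(=O)c1c(C)cc(O)c(C)c1OC
F5 | step 7 | 3-(1,3-dioxolan-2-yl)-2,4-bis[(4-methoxybenzyl)oxy]-6-methylbenzoyl fluoride | O=C(F)c1c(C)cc(OCc2ccc(OC)cc2)c(C2OCCO2)c1OCc1ccc(OC)cc1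
F6 | step 6 | 4,4,4-trichloro-3-methylbutan-2-one (racemic) | CC(=O)C(C)C(Cl)(Cl)Cl
F7 | step 6 | 4,4-dichloro-3-methylbut-3-en-2-one | CC(=O)C(C)=C(Cl)Cl
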